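## Retrosynthetic overview

1. C3: catalyst-controlled Et2Zn addition to a C3 enal; C4=C5: Wittig olefination of a C5 aldehyde.
2. C6–C7: Evans-syn titanium propionate aldol (thiazolidinethione auxiliary) on the C7 dienal sets C6 and C7 together.
3. C8=C9 and C10=C11: two successive stabilized-ylide Wittig homologations starting from the C11 aldehyde.
4. C12: Evans methylation of an N-styrylacetyl oxazolidinone; the E-styrene comes ready-made in (E)-4-phenylbut-3-enoic acid.
5. Ring formation: none. The target is acyclic, its only ring (phenyl) is bought in, and the chain is grown linearly from C14 towards C1.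

Assumption: the N-propanoyl thiazolidinethione auxiliary and the two stabilized phosphoranes are taken as purchasable; atom labels C1–C14 refer to the target chain (ethyl end = C1).

## Route

Step 1
Reactants: 1 (E)-4-phenylbut-3-enoic acid; 2 (S)-4-benzyloxazolidin-2-one
Product: 4 (S)-4-benzyl-3-[(E)-4-phenylbut-3-enoyl]oxazolidin-2-one, via mixed pivalic anhydride 3 (not isolated)
Conditions: PivCl, Et3N, THF, −20 °C; then LiCl, 2, −20 °C → rt
Reagents that add atoms: none
Why: N-acylation of the oxazolidinone by the mixed anhydride (LiCl/Et3N activation) is mild enough to leave the β,γ-styrenyl double bond in place.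

Step 2
Reactants: 4 (S)-4-benzyl-3-[(E)-4-phenylbut-3-enoyl]oxazolidin-2-one
Product: 6 (S)-4-benzyl-3-[(2S,3E)-2-methyl-4-phenylbut-3-enoyl]oxazolidin-2-one, via sodium dienolate 5 (not isolated)
Conditions: NaN(SiMe3)2, THF, −78 °C; MeI, −78 → −40 °C; AcOH quench at −78 °C
Reagents that add atoms: iodomethane, CI
Why: Evans asymmetric alkylation: the chelated Z-dienolate is methylated at the α-carbon on the face opposite the auxiliary benzyl group, which sets C12 as S (minor diastereomer removed by chromatography).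

Step 3
Reactants: 6 (S)-4-benzyl-3-[(2S,3E)-2-methyl-4-phenylbut-3-enoyl]oxazolidin-2-one
Product: 7 (2S,3E)-2-methyl-4-phenylbut-3-en-1-ol
Conditions: LiBH4, Et2O/THF, 0 °C → rt; aq. NaOH work-up
Reagents that add atoms: none
Why: Reductive cleavage of the imide with LiBH4 gives the primary alcohol and returns the auxiliary without touching the stereocentre or the styrene.

Step 4
Reactants: 7 (2S,3E)-2-methyl-4-phenylbut-3-en-1-ol
Product: 9 ethyl (2E,4S,5E)-2,4-dimethyl-6-phenylhexa-2,5-dienoate, via aldehyde 8 (not isolated)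
Conditions: DMP, pyridine, CH2Cl2, 0 °C; then Ph3P=C(Me)CO2Et, 0 °C → rt
Reagents that add atoms: ethyl 2-(triphenylphosphoranylidene)propanoate, CCOC(=O)C(C)=P(c1ccccc1)(c1ccccc1)c1ccccc1
Why: Dess–Martin oxidation followed in the same flask by a Wittig reaction with the ester-stabilized ylide traps the epimerizable β,γ-unsaturated aldehyde at or below room temperature and gives the E-trisubstituted enoate.

Step 5
Reactants: 9 ethyl (2E,4S,5E)-2,4-dimethyl-6-phenylhexa-2,5-dienoate
Product: 10 (2E,4S,5E)-2,4-dimethyl-6-phenylhexa-2,5-dien-1-ol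
Conditions: i-Bu2AlH, CH2Cl2, −78 °C; aq. potassium sodium tartrate
Reagents that add atoms: none
Why: 1,2-Reduction of the enoate by the aluminium hydride at low temperature gives the allylic alcohol and leaves both alkenes and C12 untouched.

Step 6
Reactants: 10 (2E,4S,5E)-2,4-dimethyl-6-phenylhexa-2,5-dien-1-ol
Product: 12 (2E,4E,6S,7E)-2,4,6-trimethyl-8-phenylocta-2,4,7-trienal, via enal 11 (not isolated)
Conditions: MnO2 (activated, excess), Ph3P=C(Me)CHO, toluene, rt → 80 °C
Reagents that add atoms: 2-(triphenylphosphoranylidene)propanal, CC(C=O)=P(c1ccccc1)(c1ccccc1)c1ccccc1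
Why: Tandem allylic oxidation–Wittig olefination: the enal is intercepted by the formyl-stabilized ylide to give the E,E-dienal, which is more conjugated and reacts more slowly than the enal.

Step 7
Reactants: 13 (R)-4-benzyl-3-propanoylthiazolidine-2-thione; 12 (2E,4E,6S,7E)-2,4,6-trimethyl-8-phenylocta-2,4,7-trienal
Product: 15 (R)-4-benzyl-3-[(2R,3R,4E,6E,8S,9E)-3-hydroxy-2,4,6,8-tetramethyl-10-phenyldeca-4,6,9-trienoyl]thiazolidine-2-thione, via chlorotitanium enolate 14 (not isolated)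
Conditions: TiCl4, i-Pr2NEt, NMP, CH2Cl2, 0 °C; then 12, −78 → 0 °C; sat. aq. NH4Cl
Reagents that add atoms: none
Why: Crimmins titanium aldol under Evans-syn conditions: the Z-enolate reacts through a closed, non-chelated Zimmerman–Traxler transition state on the face away from the auxiliary benzyl group, so the (R)-auxiliary sets C6 and C7 syn in the required absolute sense.

Step 8
Reactants: 15 (R)-4-benzyl-3-[(2R,3R,4E,6E,8S,9E)-3-hydroxy-2,4,6,8-tetramethyl-10-phenyldeca-4,6,9-trienoyl]thiazolidine-2-thione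
Product: 16 (R)-4-benzyl-3-[(2R,3R,4E,6E,8S,9E)-3-(tert-butyldimethylsilyloxy)-2,4,6,8-tetramethyl-10-phenyldeca-4,6,9-trienoyl]thiazolidine-2-thione
Conditions: TBSOTf, 2,6-lutidine, CH2Cl2, 0 °C
Reagents that add atoms: tert-butyldimethylsilyl trifluoromethanesulfonate, CC(C)(C)[Si](C)(C)OS(=O)(=O)C(F)(F)F
Why: Silylation of the hindered allylic alcohol with the silyl triflate protects C7–OH against retro-aldol and elimination in the following steps.

Step 9
Reactants: 16 (R)-4-benzyl-3-[(2R,3R,4E,6E,8S,9E)-3-(tert-butyldimethylsilyloxy)-2,4,6,8-tetramethyl-10-phenyldeca-4,6,9-trienoyl]thiazolidine-2-thione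
Product: 17 (2R,3R,4E,6E,8S,9E)-3-(tert-butyldimethylsilyloxy)-2,4,6,8-tetramethyl-10-phenyldeca-4,6,9-trienal
Conditions: i-Bu2AlH, CH2Cl2, −78 °C; aq. potassium sodium tartrate
Reagents that add atoms: none
Why: Partial reduction of the activated N-acyl thiazolidinethione stops at the aldehyde at −78 °C and releases the auxiliary without epimerizing C6.

Step 10
Reactants: 17 (2R,3R,4E,6E,8S,9E)-3-(tert-butyldimethylsilyloxy)-2,4,6,8-tetramethyl-10-phenyldeca-4,6,9-trienal
Product: 18 (2E,4S,5R,6E,8E,10S,11E)-5-(tert-butyldimethylsilyloxy)-2,4,6,8,10-pentamethyl-12-phenyldodeca-2,6,8,11-tetraenal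
Conditions: Ph3P=C(Me)CHO, toluene, 90 °C
Reagents that add atoms: 2-(triphenylphosphoranylidene)propanal, CC(C=O)=P(c1ccccc1)(c1ccccc1)c1ccccc1
Why: Wittig olefination with the formyl-stabilized ylide gives the E-trisubstituted enal under neutral conditions that do not epimerize the α-stereocentre.

Step 11
Reactants: 18 (2E,4S,5R,6E,8E,10S,11E)-5-(tert-butyldimethylsilyloxy)-2,4,6,8,10-pentamethyl-12-phenyldodeca-2,6,8,11-tetraenal
Product: 19 (3R,4E,6S,7R,8E,10E,12S,13E)-7-(tert-butyldimethylsilyloxy)-4,6,8,10,12-pentamethyl-14-phenyltetradeca-4,8,10,13-tetraen-3-ol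
Conditions: Et2Zn, (2R)-(+)-3-exo-morpholinoisoborneol [(+)-MIB] (5 mol %), toluene/hexane, 0 °C; sat. aq. NH4Cl
Reagents that add atoms: diethylzinc, CC[Zn]CC
Why: Amino-alcohol-catalysed enantioselective alkylzinc addition to the enal under catalyst control: the (−)-ligand gives S carbinols with aldehydes of this type, so the (+)-ligand sets C3 as R (any C3 epimer is a separable diastereomer).

Step 12
Reactants: 19 (3R,4E,6S,7R,8E,10E,12S,13E)-7-(tert-butyldimethylsilyloxy)-4,6,8,10,12-pentamethyl-14-phenyltetradeca-4,8,10,13-tetraen-3-ol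
Product: 20 (3R,4E,6S,7R,8E,10E,12S,13E)-4,6,8,10,12-pentamethyl-14-phenyltetradeca-4,8,10,13-tetraene-3,7-diol
Conditions: Bu4NF, THF, rt
Reagents that add atoms: none
Why: Fluoride-mediated desilylation under non-acidic conditions frees C7–OH without ionizing the dienylic alcohol.

## Compound list

1 | (E)-4-phenylbut-3-enoic acid | OC(=O)C/C=C/c1ccccc1 | starting material
2 | (S)-4-benzyloxazolidin-2-one | O=C1N[C@@H](Cc2ccccc2)CO1 | starting material
3 | 2,2-dimethylpropanoic (E)-4-phenylbut-3-enoic anhydride (mixed pivalic anhydride) | CC(C)(C)C(=O)OC(=O)C/C=C/c1ccccc1 | intermediate (not isolated)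
4 | (S)-4-benzyl-3-[(E)-4-phenylbut-3-enoyl]oxazolidin-2-one | O=C(C/C=C/c1ccccc1)N1[C@@H](Cc2ccccc2)COC1=O | intermediate
5 | sodium (1Z,3E)-1-[(4S)-4-benzyl-2-oxooxazolidin-3-yl]-4-phenylbuta-1,3-dien-1-olate | [Na+].[O-]/C(=C\C=C\c1ccccc1)N1[C@@H](Cc2ccccc2)COC1=O | intermediate (not isolated)
6 | (S)-4-benzyl-3-[(2S,3E)-2-methyl-4-phenylbut-3-enoyl]oxazolidin-2-one | O=C([C@@H](C)/C=C/c1ccccc1)N1[C@@H](Cc2ccccc2)COC1=O | intermediate
7 | (2S,3E)-2-methyl-4-phenylbut-3-en-1-ol | OC[C@@H](C)/C=C/c1ccccc1 | intermediate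
8 | (2S,3E)-2-methyl-4-phenylbut-3-enal | O=C[C@@H](C)/C=C/c1ccccc1 | intermediate (not isolated)
9 | ethyl (2E,4S,5E)-2,4-dimethyl-6-phenylhexa-2,5-dienoate | CCOC(=O)/C(C)=C/[C@@H](C)/C=C/c1ccccc1 | intermediate
10 | (2E,4S,5E)-2,4-dimethyl-6-phenylhexa-2,5-dien-1-ol | OC/C(C)=C/[C@@H](C)/C=C/c1ccccc1 | intermediate
11 | (2E,4S,5E)-2,4-dimethyl-6-phenylhexa-2,5-dienal | O=C/C(C)=C/[C@@H](C)/C=C/c1ccccc1 | intermediate (not isolated)
12 | (2E,4E,6S,7E)-2,4,6-trimethyl-8-phenylocta-2,4,7-trienal | O=C/C(C)=C/C(C)=C/[C@@H](C)/C=C/c1ccccc1 | intermediate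
13 | (R)-4-benzyl-3-propanoylthiazolidine-2-thione | CCC(=O)N1[C@H](Cc2ccccc2)CSC1=S | starting material
14 | (R)-4-benzyl-3-[(Z)-1-(trichlorotitanyloxy)prop-1-en-1-yl]thiazolidine-2-thione (chlorotitanium Z-enolate of 13) | C/C=C(\O[Ti](Cl)(Cl)Cl)N1[C@H](Cc2ccccc2)CSC1=S | intermediate (not isolated)
15 | (R)-4-benzyl-3-[(2R,3R,4E,6E,8S,9E)-3-hydroxy-2,4,6,8-tetramethyl-10-phenyldeca-4,6,9-trienoyl]thiazolidine-2-thione | O=C([C@H](C)[C@@H](O)/C(C)=C/C(C)=C/[C@@H](C)/C=C/c1ccccc1)N1[C@H](Cc2ccccc2)CSC1=S | intermediate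
16 | (R)-4-benzyl-3-[(2R,3R,4E,6E,8S,9E)-3-(tert-butyldimethylsilyloxy)-2,4,6,8-tetramethyl-10-phenyldeca-4,6,9-trienoyl]thiazolidine-2-thione | O=C([C@H](C)[C@@H](O[Si](C)(C)C(C)(C)C)/C(C)=C/C(C)=C/[C@@H](C)/C=C/c1ccccc1)N1[C@H](Cc2ccccc2)CSC1=S | intermediate
17 | (2R,3R,4E,6E,8S,9E)-3-(tert-butyldimethylsilyloxy)-2,4,6,8-tetramethyl-10-phenyldeca-4,6,9-trienal | O=C[C@H](C)[C@@H](O[Si](C)(C)C(C)(C)C)/C(C)=C/C(C)=C/[C@@H](C)/C=C/c1ccccc1 | intermediate
18 | (2E,4S,5R,6E,8E,10S,11E)-5-(tert-butyldimethylsilyloxy)-2,4,6,8,10-pentamethyl-12-phenyldodeca-2,6,8,11-tetraenal | O=C/C(C)=C/[C@H](C)[C@@H](O[Si](C)(C)C(C)(C)C)/C(C)=C/C(C)=C/[C@@H](C)/C=C/c1ccccc1 | intermediate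
19 | (3R,4E,6S,7R,8E,10E,12S,13E)-7-(tert-butyldimethylsilyloxy)-4,6,8,10,12-pentamethyl-14-phenyltetradeca-4,8,10,13-tetraen-3-ol | CC[C@@H](O)/C(C)=C/[C@H](C)[C@@H](O[Si](C)(C)C(C)(C)C)/C(C)=C/C(C)=C/[C@@H](C)/C=C/c1ccccc1 | intermediate
20 | (3R,4E,6S,7R,8E,10E,12S,13E)-4,6,8,10,12-pentamethyl-14-phenyltetradeca-4,8,10,13-tetraene-3,7-diol | CC[C@@H](O)/C(C)=C/[C@H](C)[C@@H](O)/C(C)=C/C(C)=C/[C@@H](C)/C=C/c1ccccc1 | target

## Step count and risks

Total step count: 12. Longest linear sequence: 12 steps (1 → 20; the route is fully linear).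

The three steps most likely to fail:

Step 4. Aldehyde 8 carries an α-stereocentre that is both allylic and α to the carbonyl, so it can racemize or slip into conjugation before the ylide traps it. The fallback sets out from alcohol 7 and comes back at enoate 9 without ever making a carbonyl at C11. Appel iodination of 7 (I2, PPh3, imidazole, CH2Cl2, 0 °C) gives [(1E,3S)-4-iodo-3-methylbut-1-en-1-yl]benzene F1. Alkylation of the lithium enolate of ethyl 2-(phenylselanyl)propanoate (LiN(i-Pr)2, THF/DMPU, −78 → 0 °C) with F1 gives ethyl (4R,5E)-2,4-dimethyl-6-phenyl-2-(phenylselanyl)hex-5-enoate F2 as a mixture of C2 epimers. H2O2/pyridine (CH2Cl2, 0 °C) oxidizes it to ethyl (4R,5E)-2,4-dimethyl-6-phenyl-2-(phenylseleninyl)hex-5-enoate F3, which undergoes syn-elimination on warming to rt to give 9. The E-enoate is expected as the major product; the α-methylene isomer would have to be removed by chromatography.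

Step 6. The tandem oxidation–Wittig with the formyl ylide can over-homologate (the product 12 is itself an enal) or stall at 80 °C. The fallback sets out from allylic alcohol 10 and comes back at dienal 12 by working at the ester oxidation level. 10 is oxidized with MnO2 in the presence of Ph3P=C(Me)CO2Et (CH2Cl2, 40 °C; enal 11 is again trapped in the flask) to give ethyl (2E,4E,6S,7E)-2,4,6-trimethyl-8-phenylocta-2,4,7-trienoate F4, which cannot react further with the ylide. i-Bu2AlH (CH2Cl2, −78 °C) gives (2E,4E,6S,7E)-2,4,6-trimethyl-8-phenylocta-2,4,7-trien-1-ol F5, and MnO2 (CH2Cl2, rt) then gives 12.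

Step 11. The catalytic ethylation may give low conversion or poor facial selectivity on this hindered, polyunsaturated enal. The fallback sets out from aldehyde 17 and comes back at 19, replacing aldehyde alkylation by ketone reduction. Horner–Wadsworth–Emmons reaction of 17 with diethyl (3-oxopentan-2-yl)phosphonate (Ba(OH)2, wet THF, rt) gives (4E,6S,7R,8E,10E,12S,13E)-7-(tert-butyldimethylsilyloxy)-4,6,8,10,12-pentamethyl-14-phenyltetradeca-4,8,10,13-tetraen-3-one F6. Corey–Bakshi–Shibata reduction ((S)-Me-CBS, i.e. (3aS)-1-methyl-3,3-diphenyltetrahydro-1H,3H-pyrrolo[1,2-c][1,3,2]oxazaborole, with BH3·SMe2, toluene, −40 °C) treats the α-methylalkenyl group as the large substituent and delivers the 3R alcohol 19.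

Further compounds

F1 | step 4 | [(1E,3S)-4-iodo-3-methylbut-1-en-1-yl]benzene | IC[C@@H](C)/C=C/c1ccccc1
F2 | step 4 | ethyl (4R,5E)-2,4-dimethyl-6-phenyl-2-(phenylselanyl)hex-5-enoate (C2 epimers) | CCOC(=O)C(C)([Se]c1ccccc1)C[C@@H](C)/C=C/c1ccccc1
F3 | step 4 | ethyl (4R,5E)-2,4-dimethyl-6-phenyl-2-(phenylseleninyl)hex-5-enoate (C2 epimers) | CCOC(=O)C(C)([Se](=O)c1ccccc1)C[C@@H](C)/C=C/c1ccccc1
F4 | step 6 | ethyl (2E,4E,6S,7E)-2,4,6-trimethyl-8-phenylocta-2,4,7-trienoate | CCOC(=O)/C(C)=C/C(C)=C/[C@@H](C)/C=C/c1ccccc1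
F5 | step 6 | (2E,4E,6S,7E)-2,4,6-trimethyl-8-phenylocta-2,4,7-trien-1-ol | OC/C(C)=C/C(C)=C/[C@@H](C)/C=C/c1ccccc1
F6 | step 11 | (4E,6S,7R,8E,10E,12S,13E)-7-(tert-butyldimethylsilyloxy)-4,6,8,10,12-pentamethyl-14-phenyltetradeca-4,8,10,13-tetraen-3-one | CCC(=O)/C(C)=C/[C@H](C)[C@@H](O[Si](C)(C)C(C)(C)C)/C(C)=C/C(C)=C/[C@@H](C)/C=C/c1ccccc1
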